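**Plan** (heptane chain numbered C1 at the guaiacyl end to C7 at the syringyl end)

1. Retrosynthesis: the phenols are masked as benzyl ethers and the two acetates go back to the acetonide of the syn-3,5-diol. C1–C2 (guaiacyl CH2–CH2) is then cut as a reductive doubly decarboxylative coupling, and the syringyl ring–C7 bond as a nickel cross-electrophile coupling.
2. Feature that allows the C1–C2 event: C1 is the benzylic CH2 of the guaiacyl ring (ring-stabilised radical, the α-carbon of homovanillic acid). C2 is the CH2 beside the oxygenated C3 of a 3,5-syn-dioxygenated chain (the α-carbon of a statin-type 3,5-dihydroxy acid). The bond is thus the formal cross-Kolbe dimer of two carboxylic acids.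
3. What remains (C2–C7 with both oxygens) is the commercial atorvastatin side-chain nitrile ester 1. Its 1,3-dioxane (acetonide) ring serves as a temporary ring through the coupling and the N-acyloxyphthalimide esters as activating groups; both are removed afterwards.
4. Forward: ester end of 1 → CH2OH → CH2Br → aryl (syringyl ring); nitrile end → CHO → CO2H → redox-active ester; coupling with the homovanillic ester; acetonide → diol → diacetate; hydrogenolysis.
5. Stereochemistry: C3 (R) and C5 (S) are the two stereocentres of (4R,6R)-1 and are never touched. The syn-diol is pseudo-meso, so the absolute configuration is fixed by sending the syringyl ring to the ester end and the guaiacyl unit to the nitrile end of 1.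

Key step: step 9

Remark: 1, 4 and 11 are taken to be commercial. All dioxanes are 4,6-cis as in 1; the CIP descriptors change along the route only because substituent priorities change.

**Step 1**
Reactants: 1 tert-butyl 2-[(4R,6R)-6-(cyanomethyl)-2,2-dimethyl-1,3-dioxan-4-yl]acetate
Product: 2 2-[(4R,6S)-6-(2-hydroxyethyl)-2,2-dimethyl-1,3-dioxan-4-yl]acetonitrile
Conditions: LiBH4 (3 equiv), MeOH (3 equiv), THF, 0 to 40 °C; then water
Reagents that add atoms: none
Why: Chemoselective borohydride reduction of an ester should give the primary alcohol, since LiBH4 attacks neither the nitrile nor the acetal and no stereocentre is involved.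

**Step 2**
Reactants: 2 2-[(4R,6S)-6-(2-hydroxyethyl)-2,2-dimethyl-1,3-dioxan-4-yl]acetonitrile
Product: 3 2-[(4R,6R)-6-(2-bromoethyl)-2,2-dimethyl-1,3-dioxan-4-yl]acetonitrile
Conditions: CBr4, PPh3, CH2Cl2, 0 °C
Reagents that add atoms: carbon tetrabromide, BrC(Br)(Br)Br
Why: The Appel reaction should convert the primary alcohol into the bromide through the alkoxyphosphonium salt under neutral conditions that spare acetonide and nitrile.

**Step 3**
Reactants: 4 4-bromo-2,6-dimethoxyphenol
Product: 5 2-(benzyloxy)-5-bromo-1,3-dimethoxybenzene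
Conditions: BnBr, K2CO3, DMF, 60 °C
Reagents that add atoms: benzyl bromide, BrCc1ccccc1
Why: Williamson ether synthesis on the acidic phenol should give the benzyl ether, which masks the syringyl phenol until the last step.

**Step 4**
Reactants: 3 2-[(4R,6R)-6-(2-bromoethyl)-2,2-dimethyl-1,3-dioxan-4-yl]acetonitrile and 5 2-(benzyloxy)-5-bromo-1,3-dimethoxybenzene
Product: 6 2-[(4R,6S)-6-[2-(4-benzyloxy-3,5-dimethoxyphenyl)ethyl]-2,2-dimethyl-1,3-dioxan-4-yl]acetonitrile
Conditions: NiI2·xH2O (10 mol %), 4,4'-dimethoxy-2,2'-bipyridine (10 mol %), NaI (25 mol %), pyridine (10 mol %), Zn dust (2 equiv), DMPU, 60 °C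
Reagents that add atoms: none
Why: Nickel-catalysed reductive cross-electrophile coupling of an aryl bromide with a primary alkyl bromide (arylnickel captures the primary alkyl radical) should form the aryl–C7 bond and tolerates nitrile, acetal and benzyl ether.

**Step 5**
Reactants: 6 2-[(4R,6S)-6-[2-(4-benzyloxy-3,5-dimethoxyphenyl)ethyl]-2,2-dimethyl-1,3-dioxan-4-yl]acetonitrile
Product: 8 2-[(4S,6S)-6-[2-(4-benzyloxy-3,5-dimethoxyphenyl)ethyl]-2,2-dimethyl-1,3-dioxan-4-yl]acetaldehyde, via N-diisobutylalumanyl aldimine 7 (not isolated)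
Conditions: DIBAL-H (1.3 equiv), CH2Cl2, −78 °C; then aq. Rochelle salt, rt
Reagents that add atoms: water, O; diisobutylaluminium hydride, CC(C)C[AlH]CC(C)C (its aluminium is held only in 7)
Why: Partial hydride reduction of a nitrile with DIBAL-H should stop at the N-aluminated aldimine, which hydrolyses on work-up to the aldehyde; the ring stereocentre is β to the carbonyl and cannot epimerise.

**Step 6**
Reactants: 8 2-[(4S,6S)-6-[2-(4-benzyloxy-3,5-dimethoxyphenyl)ethyl]-2,2-dimethyl-1,3-dioxan-4-yl]acetaldehyde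
Product: 9 2-[(4S,6S)-6-[2-(4-benzyloxy-3,5-dimethoxyphenyl)ethyl]-2,2-dimethyl-1,3-dioxan-4-yl]acetic acid
Conditions: NaClO2, NaH2PO4, 2-methyl-2-butene (excess), t-BuOH/H2O, 0 °C to rt
Reagents that add atoms: sodium chlorite, [Na+].[O-]Cl=O
Why: Pinnick oxidation should give the acid at buffered pH without β-elimination, the alkene scavenger keeping HOCl away from the electron-rich ring.

**Step 7**
Reactants: 9 2-[(4S,6S)-6-[2-(4-benzyloxy-3,5-dimethoxyphenyl)ethyl]-2,2-dimethyl-1,3-dioxan-4-yl]acetic acid
Product: 10 1,3-dioxoisoindolin-2-yl 2-[(4S,6S)-6-[2-(4-benzyloxy-3,5-dimethoxyphenyl)ethyl]-2,2-dimethyl-1,3-dioxan-4-yl]acetate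
Conditions: N-hydroxyphthalimide, DIC, DMAP (10 mol %), CH2Cl2, rt
Reagents that add atoms: N-hydroxyphthalimide, O=C1c2ccccc2C(=O)N1O
Why: Steglich-type carbodiimide esterification should give the redox-active ester that turns the carboxyl group into a latent primary radical at C2.

**Step 8**
Reactants: 11 2-(4-benzyloxy-3-methoxyphenyl)acetic acid
Product: 12 1,3-dioxoisoindolin-2-yl 2-(4-benzyloxy-3-methoxyphenyl)acetate
Conditions: N-hydroxyphthalimide, DIC, CH2Cl2, rt (no base)
Reagents that add atoms: N-hydroxyphthalimide, O=C1c2ccccc2C(=O)N1O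
Why: Carbodiimide esterification without added base should give the redox-active ester of the arylacetic acid, the latent guaiacyl benzyl radical (C1).

**Step 9**
Reactants: 10 1,3-dioxoisoindolin-2-yl 2-[(4S,6S)-6-[2-(4-benzyloxy-3,5-dimethoxyphenyl)ethyl]-2,2-dimethyl-1,3-dioxan-4-yl]acetate and 12 1,3-dioxoisoindolin-2-yl 2-(4-benzyloxy-3-methoxyphenyl)acetate
Product: 13 (4R,6S)-4-[2-(4-benzyloxy-3-methoxyphenyl)ethyl]-6-[2-(4-benzyloxy-3,5-dimethoxyphenyl)ethyl]-2,2-dimethyl-1,3-dioxane
Conditions: 12 (3 equiv), NiCl2·6H2O (20 mol %), 2,2':6',2''-terpyridine (20 mol %), AgNO3 (0.3 equiv), Mg anode/RVC cathode, undivided cell, NMP, constant current, rt; then aq. NH4Cl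
Reagents that add atoms: none
Why: Proposed new method: each N-acyloxyphthalimide takes up one electron from the cathodically generated low-valent Ni–terpyridine complex, loses phthalimide anion and CO2 and releases a radical (the unstabilised primary radical at C2 from 10, the ring-stabilised guaiacyl benzyl radical at C1 from 12); nickel binds the two one after the other and reductive elimination from the dialkylnickel(III) forms C1–C2, the Mg anode supplying the electrons. The closest known reaction type is the Ni-electrocatalytic doubly decarboxylative C(sp3)–C(sp3) cross-coupling of two alkyl redox-active esters with one partner in excess, shown for primary and secondary alkyl esters including oxygenated polyketide-type acids; an electron-rich arylacetic ester as the benzyl partner is the part that is not established. No ring is closed and no stereocentre is formed; C3 lies β to the radical centre, its C–O bond is not broken by a carbon radical, and the configuration of 10 should be carried over unchanged. The step needs cross- over homo-coupling, which is secured by the threefold excess of the cheap ester 12, by the unlike character of the two radicals (a transient alkyl radical that nickel binds quickly and a persistent benzyl radical that then meets the alkylnickel species), and by the easy removal of the non-polar bibenzyl dimer. It also needs the β-oxygen to stay in place, which the 1,3-dioxane ring secures because an acetal oxygen is a poor leaving group and C–C reductive elimination from Ni(III) is fast.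

**Step 10**
Reactants: 13 (4R,6S)-4-[2-(4-benzyloxy-3-methoxyphenyl)ethyl]-6-[2-(4-benzyloxy-3,5-dimethoxyphenyl)ethyl]-2,2-dimethyl-1,3-dioxane
Product: 14 (3R,5S)-1-(4-benzyloxy-3-methoxyphenyl)-7-(4-benzyloxy-3,5-dimethoxyphenyl)heptane-3,5-diol
Conditions: AcOH/H2O (4:1), 45 °C
Reagents that add atoms: none
Why: Acid-catalysed acetal hydrolysis should release the syn-diol unchanged, since neither carbinol carbon can ionise under these conditions.

**Step 11**
Reactants: 14 (3R,5S)-1-(4-benzyloxy-3-methoxyphenyl)-7-(4-benzyloxy-3,5-dimethoxyphenyl)heptane-3,5-diol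
Product: 15 (3R,5S)-1-(4-benzyloxy-3-methoxyphenyl)-7-(4-benzyloxy-3,5-dimethoxyphenyl)heptane-3,5-diyl diacetate
Conditions: Ac2O, pyridine, DMAP (5 mol %), CH2Cl2, rt
Reagents that add atoms: acetic anhydride, CC(=O)OC(C)=O
Why: DMAP-catalysed acylation should acetylate only the C3 and C5 hydroxyls, because both phenols are still benzylated.

**Step 12**
Reactants: 15 (3R,5S)-1-(4-benzyloxy-3-methoxyphenyl)-7-(4-benzyloxy-3,5-dimethoxyphenyl)heptane-3,5-diyl diacetate
Product: 16 (3R,5S)-1-(4-hydroxy-3-methoxyphenyl)-7-(4-hydroxy-3,5-dimethoxyphenyl)heptane-3,5-diyl diacetate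
Conditions: H2 (1 atm), 10% Pd/C, EtOAc, rt
Reagents that add atoms: none
Why: Catalytic hydrogenolysis should cleave both aryl benzyl ethers while the alkyl acetates and the stereocentres stay untouched.

**Compound list**

1 | tert-butyl 2-[(4R,6R)-6-(cyanomethyl)-2,2-dimethyl-1,3-dioxan-4-yl]acetate | N#CC[C@H](C[C@H](CC(=O)OC(C)(C)C)O1)OC1(C)C | starting material
2 | 2-[(4R,6S)-6-(2-hydroxyethyl)-2,2-dimethyl-1,3-dioxan-4-yl]acetonitrile | N#CC[C@H](C[C@H](CCO)O1)OC1(C)C | intermediate
3 | 2-[(4R,6R)-6-(2-bromoethyl)-2,2-dimethyl-1,3-dioxan-4-yl]acetonitrile | N#CC[C@H](C[C@H](CCBr)O1)OC1(C)C | intermediate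
4 | 4-bromo-2,6-dimethoxyphenol | COc1cc(Br)cc(OC)c1O | starting material
5 | 2-(benzyloxy)-5-bromo-1,3-dimethoxybenzene | COc1cc(Br)cc(OC)c1OCc1ccccc1 | intermediate
6 | 2-[(4R,6S)-6-[2-(4-benzyloxy-3,5-dimethoxyphenyl)ethyl]-2,2-dimethyl-1,3-dioxan-4-yl]acetonitrile | N#CC[C@H](C[C@H](CCc2cc(OC)c(OCc3ccccc3)c(OC)c2)O1)OC1(C)C | intermediate
7 | N-(diisobutylalumanyl) aldimine of 8 (ring stereocentres as in 6) | CC(C)C[Al](CC(C)C)N=CC[C@H](C[C@H](CCc2cc(OC)c(OCc3ccccc3)c(OC)c2)O1)OC1(C)C | intermediate
8 | 2-[(4S,6S)-6-[2-(4-benzyloxy-3,5-dimethoxyphenyl)ethyl]-2,2-dimethyl-1,3-dioxan-4-yl]acetaldehyde | O=CC[C@H](C[C@H](CCc2cc(OC)c(OCc3ccccc3)c(OC)c2)O1)OC1(C)C | intermediate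
9 | 2-[(4S,6S)-6-[2-(4-benzyloxy-3,5-dimethoxyphenyl)ethyl]-2,2-dimethyl-1,3-dioxan-4-yl]acetic acid | OC(=O)C[C@H](C[C@H](CCc2cc(OC)c(OCc3ccccc3)c(OC)c2)O1)OC1(C)C | intermediate
10 | 1,3-dioxoisoindolin-2-yl 2-[(4S,6S)-6-[2-(4-benzyloxy-3,5-dimethoxyphenyl)ethyl]-2,2-dimethyl-1,3-dioxan-4-yl]acetate | O=C(C[C@H](C[C@H](CCc2cc(OC)c(OCc3ccccc3)c(OC)c2)O1)OC1(C)C)ON4C(=O)c5ccccc5C4=O | intermediate
11 | 2-(4-benzyloxy-3-methoxyphenyl)acetic acid | COc1cc(CC(=O)O)ccc1OCc1ccccc1 | starting material
12 | 1,3-dioxoisoindolin-2-yl 2-(4-benzyloxy-3-methoxyphenyl)acetate | COc1cc(CC(=O)ON2C(=O)c3ccccc3C2=O)ccc1OCc1ccccc1 | intermediate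
13 | (4R,6S)-4-[2-(4-benzyloxy-3-methoxyphenyl)ethyl]-6-[2-(4-benzyloxy-3,5-dimethoxyphenyl)ethyl]-2,2-dimethyl-1,3-dioxane | COc1cc(CC[C@H](C[C@H](CCc2cc(OC)c(OCc3ccccc3)c(OC)c2)O4)OC4(C)C)ccc1OCc1ccccc1 | intermediate
14 | (3R,5S)-1-(4-benzyloxy-3-methoxyphenyl)-7-(4-benzyloxy-3,5-dimethoxyphenyl)heptane-3,5-diol | COc1cc(CC[C@H](C[C@H](CCc2cc(OC)c(OCc3ccccc3)c(OC)c2)O)O)ccc1OCc1ccccc1 | intermediate
15 | (3R,5S)-1-(4-benzyloxy-3-methoxyphenyl)-7-(4-benzyloxy-3,5-dimethoxyphenyl)heptane-3,5-diyl diacetate | COc1cc(CC[C@H](C[C@H](CCc2cc(OC)c(OCc3ccccc3)c(OC)c2)OC(C)=O)OC(C)=O)ccc1OCc1ccccc1 | intermediate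
16 | (3R,5S)-1-(4-hydroxy-3-methoxyphenyl)-7-(4-hydroxy-3,5-dimethoxyphenyl)heptane-3,5-diyl diacetate | COc1cc(CC[C@H](C[C@H](CCc2cc(OC)c(O)c(OC)c2)OC(C)=O)OC(C)=O)ccc1O | target

**Step count**

Total: 12 steps. Longest linear sequence: 10 steps (steps 1, 2, 4, 5, 6, 7, 9, 10, 11, 12, from 1 to 16).

**Steps most likely to fail**

1. Step 9 (carries the label). The two radicals may partition unproductively: the benzyl radical dimerises or is reduced, the primary radical is lost to hydrodecarboxylation, and cross-coupling stays minor. The fallback uses known chemistry, sets out from 8 and returns at 13; it joins the aryl ring to the former nitrile carbon instead. Commercial 1-(benzyloxy)-4-bromo-2-methoxybenzene and Mg give the Grignard reagent (4-benzyloxy-3-methoxyphenyl)magnesium bromide F1. This adds to aldehyde 8 (THF, −78 °C) to give the benzylic alcohol 1-(4-benzyloxy-3-methoxyphenyl)-2-[6-[2-(4-benzyloxy-3,5-dimethoxyphenyl)ethyl]-2,2-dimethyl-1,3-dioxan-4-yl]ethan-1-ol F2, as both epimers at the new carbinol carbon with the ring stereocentres as in 13. NaH, CS2 and MeI convert it into its S-methyl xanthate F3. Barton–McCombie deoxygenation (Bu3SnH, Et3B/air, toluene, rt) then removes the benzylic oxygen and should give 13.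

2. Step 4. Oxidative addition of the electron-rich aryl bromide may be slow, so that the alkyl bromide is consumed by dimerisation and hydrodehalogenation. The fallback sets out from 3 and 5 and returns at 6; it is a polar cross-coupling with a preformed organometallic. Zinc insertion into 3 (Zn dust, LiCl, THF, 50 °C) gives 2-[(4R,6R)-6-(cyanomethyl)-2,2-dimethyl-1,3-dioxan-4-yl]ethylzinc bromide F4. Negishi coupling with 5 (Pd(OAc)2, SPhos, THF, rt to 50 °C) should then give 6.

3. Step 1. Reduction of the bulky tert-butyl ester may be sluggish, and forcing conditions may begin to reduce the nitrile. The fallback sets out from 1 and returns at 2; the ester is cleaved before reduction. NaOH in aqueous MeOH/THF saponifies the ester (the nitrile hydrolyses far more slowly) to 2-[(4R,6R)-6-(cyanomethyl)-2,2-dimethyl-1,3-dioxan-4-yl]acetic acid F5. BH3·SMe2 (THF, 0 °C) then reduces the carboxylic acid chemoselectively to 2.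

**Further compounds**

F1 | step 9 | (4-benzyloxy-3-methoxyphenyl)magnesium bromide | COc1cc([Mg]Br)ccc1OCc1ccccc1
F2 | step 9 | 1-(4-benzyloxy-3-methoxyphenyl)-2-[6-[2-(4-benzyloxy-3,5-dimethoxyphenyl)ethyl]-2,2-dimethyl-1,3-dioxan-4-yl]ethan-1-ol (carbinol epimers; ring stereocentres as in 13) | COc1cc(C(O)C[C@H](C[C@H](CCc2cc(OC)c(OCc3ccccc3)c(OC)c2)O4)OC4(C)C)ccc1OCc1ccccc1
F3 | step 9 | S-methyl xanthate of F2 (O-alkyl S-methyl dithiocarbonate at the benzylic oxygen; ring stereocentres as in 13) | COc1cc(C(OC(=S)SC)C[C@H](C[C@H](CCc2cc(OC)c(OCc3ccccc3)c(OC)c2)O4)OC4(C)C)ccc1OCc1ccccc1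
F4 | step 4 | 2-[(4R,6R)-6-(cyanomethyl)-2,2-dimethyl-1,3-dioxan-4-yl]ethylzinc bromide | N#CC[C@H](C[C@H](CC[Zn]Br)O1)OC1(C)C
F5 | step 1 | 2-[(4R,6R)-6-(cyanomethyl)-2,2-dimethyl-1,3-dioxan-4-yl]acetic acid | N#CC[C@H](C[C@H](CC(=O)O)O1)OC1(C)C
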